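Everything rests on building ring A last, across the C4a=C8a bond of a finished ring C. Ring A carries oxygen on the alternate carbons C5, C7 and C8a and the benzyl carbon on C8, between C7 and C8a; this matches a 1,3-dioxygenated diene with the benzyl group on its nucleophilic terminus. One Diels–Alder benzannulation of a 5-sulfinyl-4-pyranone with a benzyl-terminated 1-methoxy-1,3-bis(silyloxy)diene forms C8–C8a and C4a–C5, and loss of sulfenic acid and methanol aromatises the new ring. The precursor is a 3-benzyloxy-2-(4-benzyloxyphenyl)-5-(p-tolylsulfinyl)pyran-4-one; every phenol travels as a benzyl ether or is set free in the key step, so a single hydrogenolysis finishes the route.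

Key step: step 10

Remark on the chemistry (assumption): sulfoxide 9 is used as the racemate and diene 16 as the crude, mainly (3Z) material with undefined C1=C2 geometry. Every stereocentre formed in step 10 is destroyed on aromatisation, and the target has none. Benzyl ethers and a 3-silyloxy diene are chosen so that no methyl ether has to be cleaved with a strong Lewis acid next to the acid-sensitive 8-benzyl group.

Step 1
Reactants: 1 3-hydroxy-4H-pyran-4-one
Product: 2 2-bromo-3-hydroxy-4H-pyran-4-one
Conditions: NBS (1.0 equiv), MeCN, 0 °C → rt, dark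
Reagents that add atoms: N-bromosuccinimide, O=C1CCC(=O)N1Br
Why: Electrophilic bromination of the enolic hydroxypyranone should go to C2, the enol carbon next to the hydroxyl, which is where 3-hydroxy-4-pyranones generally take up electrophiles.

Step 2
Reactants: 2 2-bromo-3-hydroxy-4H-pyran-4-one
Product: 3 3-(benzyloxy)-2-bromo-4H-pyran-4-one
Conditions: BnBr, K2CO3, DMF, rt
Reagents that add atoms: benzyl bromide, BrCc1ccccc1
Why: Williamson O-alkylation of the acidic enolic hydroxyl with a reactive benzylic halide under mild carbonate conditions, which should leave the vinylogous acyl bromide at C2 untouched.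

Step 3
Reactants: 3 3-(benzyloxy)-2-bromo-4H-pyran-4-one; 4 4-(benzyloxy)phenylboronic acid
Product: 5 3-(benzyloxy)-2-[4-(benzyloxy)phenyl]-4H-pyran-4-one
Conditions: Pd(PPh3)4 (5 mol %), K2CO3, dioxane/H2O, 80 °C
Reagents that add atoms: none
Why: Suzuki–Miyaura coupling, in which the C2–Br bond of a β-bromo enone should add oxidatively to zerovalent palladium with ease, as established for 2-halo-4-pyranones and 2-halochromones.

Step 4
Reactants: 5 3-(benzyloxy)-2-[4-(benzyloxy)phenyl]-4H-pyran-4-one
Product: 6 3-(benzyloxy)-2-[4-(benzyloxy)phenyl]-5-bromo-4H-pyran-4-one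
Conditions: NBS (1.05 equiv), DMF, 0 °C → rt, dark
Reagents that add atoms: N-bromosuccinimide, O=C1CCC(=O)N1Br
Why: Electrophilic α-bromination of a vinylogous ester, in which C5 is the only unsubstituted carbon that is β to the ring oxygen and α to the carbonyl, so attack there followed by proton loss is expected, as known for 4-pyranones and 4-pyridinones.

Step 5
Reactants: 6 3-(benzyloxy)-2-[4-(benzyloxy)phenyl]-5-bromo-4H-pyran-4-one; 7 4-methylbenzenethiol
Product: 8 3-(benzyloxy)-2-[4-(benzyloxy)phenyl]-5-[(4-methylphenyl)sulfanyl]-4H-pyran-4-one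
Conditions: Pd2(dba)3 (2.5 mol %), Xantphos (5 mol %), iPr2NEt, dioxane, 100 °C
Reagents that add atoms: none
Why: Palladium-catalysed C–S cross-coupling (Migita type) of an sp2 bromide with an arenethiol, in which the wide-bite-angle bisphosphine promotes C–S reductive elimination and the weak amine base limits conjugate addition of thiolate to the pyranone.

Step 6
Reactants: 8 3-(benzyloxy)-2-[4-(benzyloxy)phenyl]-5-[(4-methylphenyl)sulfanyl]-4H-pyran-4-one
Product: 9 3-(benzyloxy)-2-[4-(benzyloxy)phenyl]-5-[(4-methylphenyl)sulfinyl]-4H-pyran-4-one (racemic at sulfur)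
Conditions: mCPBA (1.0 equiv), CH2Cl2, −40 → 0 °C
Reagents that add atoms: meta-chloroperoxybenzoic acid, O=C(OO)c1cccc(Cl)c1
Why: Chemoselective peracid oxidation of sulfide to sulfoxide with one equivalent at low temperature should stop before the sulfone and spare the electron-poor pyranone double bonds; the sulfur stereocentre forms as the racemate, which does not matter because sulfur is expelled in step 10.

Step 7
Reactants: 10 methyl acetoacetate; 11 4-(benzyloxy)benzyl chloride
Product: 13 methyl 5-[4-(benzyloxy)phenyl]-3-oxopentanoate, via dilithium dianion 12 (not isolated)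
Conditions: LDA (2.2 equiv, commercial solution), THF, 0 °C; then 11, 0 °C → rt; aq. HCl work-up
Reagents that add atoms: none
Why: γ-Alkylation of an acetoacetate dianion, in which the more basic terminal carbanion of 12 displaces the benzylic chloride selectively in an SN2 reaction.

Step 8
Reactants: 13 methyl 5-[4-(benzyloxy)phenyl]-3-oxopentanoate
Product: 14 methyl 5-[4-(benzyloxy)phenyl]-3-(trimethylsilyloxy)pent-2-enoate (E/Z mixture)
Conditions: TMSCl, Et3N, toluene, rt; filtration under argon
Reagents that add atoms: chlorotrimethylsilane, C[Si](C)(C)Cl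
Why: O-Silylation of the enolised β-keto ester with a silyl chloride and a tertiary amine is the standard first stage towards 1,3-bis(silyloxy)dienes, and the E/Z ratio is irrelevant because this double bond becomes the central single bond of the diene.

Step 9
Reactants: 14 methyl 5-[4-(benzyloxy)phenyl]-3-(trimethylsilyloxy)pent-2-enoate
Product: 16 (3Z)-5-[4-(benzyloxy)phenyl]-1-methoxy-1,3-bis(trimethylsilyloxy)penta-1,3-diene, via lithium dienolate 15 (not isolated)
Conditions: LDA (1.2 equiv, commercial solution), THF, −78 °C; then TMSCl, −78 °C → rt; hexane, filtration under argon, used crude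
Reagents that add atoms: chlorotrimethylsilane, C[Si](C)(C)Cl
Why: Kinetic γ-deprotonation of the β-silyloxy enoate gives the extended ester dienolate, which is silylated on oxygen to the ketene acetal; allylic strain against the vinyl substituent should favour the (3Z) geometry, with the benzylic carbon pointing away from the diene.

Step 10
Reactants: 9 3-(benzyloxy)-2-[4-(benzyloxy)phenyl]-5-[(4-methylphenyl)sulfinyl]-4H-pyran-4-one; 16 (3Z)-5-[4-(benzyloxy)phenyl]-1-methoxy-1,3-bis(trimethylsilyloxy)penta-1,3-diene
Product: 20 3-(benzyloxy)-8-[4-(benzyloxy)benzyl]-2-[4-(benzyloxy)phenyl]-5,7-dihydroxy-4H-chromen-4-one, via cis-fused cycloadduct 17 (not isolated), via dihydrochromenone ketal 18 (not isolated), via bis-silyl ether 19 (not isolated)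
Conditions: 16 (3 equiv), toluene, rt → 90 °C; then 1 M HCl, THF, rt
Reagents that add atoms: none
Why: Proposed new method: diene 16, whose benzyl-bearing C4 is its most nucleophilic carbon, should add to the C5=C6 bond of 9 (pyranone numbering), which the C4 carbonyl and the sulfinyl group polarise so that C6, the future C8a, is electrophilic, either in an asynchronous concerted [4+2] cycloaddition or by Mukaiyama–Michael addition followed by 6-exo-trig attack of the α-sulfinyl enolate on the ketene-acetal-derived carbon, to give cis-fused adduct 17. In 17 the sulfinyl group on C4a and the hydrogen on C8a are cis, so thermal syn-elimination of the sulfenic acid restores the C4a=C8a bond (18); 1,4-elimination of methanol across C5 and C8 then aromatises ring A to bis-silyl ether 19, which dilute acid desilylates to 20. The closest known reactions are Diels–Alder benzannulations of 1-alkoxy-1-silyloxy dienes with sulfinyl- or halo-quinones and with 3-acylchromones; a plain 5-sulfinyl-4-pyranone has not been used as the dienophile in this way. Ring A is closed as a six-membered carbocycle by intermolecular [4+2] annulation that forms C8–C8a and C4a–C5. The stereocentres created at C4a, C5, C8 and C8a, and the one at sulfur, are transient and all vanish on aromatisation, so none needs control. The step needs regioselectivity (benzyl on C8) and site selectivity for C5=C6 over C2=C3: the first is secured by pairing the nucleophilic diene terminus with the β-carbon of the sulfinyl enone, the second by the sulfinyl activation of C5=C6 and by the tetrasubstituted, donor-laden nature of C2=C3.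

Step 11
Reactants: 20 3-(benzyloxy)-8-[4-(benzyloxy)benzyl]-2-[4-(benzyloxy)phenyl]-5,7-dihydroxy-4H-chromen-4-one
Product: 21 8-C-p-hydroxybenzylkaempferol, 3,5,7-trihydroxy-8-(4-hydroxybenzyl)-2-(4-hydroxyphenyl)-4H-chromen-4-one
Conditions: H2 (1 atm), Pd/C (10 wt %), THF/MeOH, rt
Reagents that add atoms: none
Why: Catalytic hydrogenolysis of the three benzyl ethers under neutral conditions should spare the flavonol C2=C3 bond and the diarylmethane C–C bonds, and it avoids the acid that could shift or cleave the electron-rich 8-benzyl group.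

Compound list

1 | 3-hydroxy-4H-pyran-4-one | O=c1ccocc1O | starting material
2 | 2-bromo-3-hydroxy-4H-pyran-4-one | O=c1ccoc(Br)c1O | intermediate
3 | 3-(benzyloxy)-2-bromo-4H-pyran-4-one | O=c1ccoc(Br)c1OCc1ccccc1 | intermediate
4 | 4-(benzyloxy)phenylboronic acid | OB(O)c1ccc(OCc2ccccc2)cc1 | starting material
5 | 3-(benzyloxy)-2-[4-(benzyloxy)phenyl]-4H-pyran-4-one | O=c1ccoc(-c2ccc(OCc3ccccc3)cc2)c1OCc1ccccc1 | intermediate
6 | 3-(benzyloxy)-2-[4-(benzyloxy)phenyl]-5-bromo-4H-pyran-4-one | O=c1c(Br)coc(-c2ccc(OCc3ccccc3)cc2)c1OCc1ccccc1 | intermediate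
7 | 4-methylbenzenethiol | Cc1ccc(S)cc1 | starting material
8 | 3-(benzyloxy)-2-[4-(benzyloxy)phenyl]-5-[(4-methylphenyl)sulfanyl]-4H-pyran-4-one | Cc1ccc(Sc2coc(-c3ccc(OCc4ccccc4)cc3)c(OCc3ccccc3)c2=O)cc1 | intermediate
9 | 3-(benzyloxy)-2-[4-(benzyloxy)phenyl]-5-[(4-methylphenyl)sulfinyl]-4H-pyran-4-one, racemic at sulfur (key-step precursor) | Cc1ccc(S(=O)c2coc(-c3ccc(OCc4ccccc4)cc3)c(OCc3ccccc3)c2=O)cc1 | intermediate
10 | methyl acetoacetate | COC(=O)CC(C)=O | starting material
11 | 4-(benzyloxy)benzyl chloride | ClCc1ccc(OCc2ccccc2)cc1 | starting material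
12 | dilithium dianion of methyl acetoacetate (not isolated) | [Li+].[Li+].COC([O-])=CC(=C)[O-] | intermediate
13 | methyl 5-[4-(benzyloxy)phenyl]-3-oxopentanoate | COC(=O)CC(=O)CCc1ccc(OCc2ccccc2)cc1 | intermediate
14 | methyl 5-[4-(benzyloxy)phenyl]-3-(trimethylsilyloxy)pent-2-enoate, E/Z mixture | COC(=O)C=C(O[Si](C)(C)C)CCc1ccc(OCc2ccccc2)cc1 | intermediate
15 | lithium (3Z)-dienolate of 14 (not isolated) | [Li+].COC([O-])=C/C(O[Si](C)(C)C)=C/Cc1ccc(OCc2ccccc2)cc1 | intermediate
16 | (3Z)-5-[4-(benzyloxy)phenyl]-1-methoxy-1,3-bis(trimethylsilyloxy)penta-1,3-diene, C1=C2 geometry undefined (key-step precursor) | COC(O[Si](C)(C)C)=C/C(O[Si](C)(C)C)=C/Cc1ccc(OCc2ccccc2)cc1 | intermediate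
17 | cis-fused cycloadduct, 3-(benzyloxy)-8-[4-(benzyloxy)benzyl]-2-[4-(benzyloxy)phenyl]-5-methoxy-4a-[(4-methylphenyl)sulfinyl]-5,7-bis(trimethylsilyloxy)-4a,5,8,8a-tetrahydro-4H-chromen-4-one; racemic, sulfinyl on C4a and H on C8a cis, configuration at sulfur, C5 and C8 undefined (not isolated) | O=C1C(OCc2ccccc2)=C(c2ccc(OCc3ccccc3)cc2)O[C@@H]2C(Cc3ccc(OCc4ccccc4)cc3)C(O[Si](C)(C)C)=CC(OC)(O[Si](C)(C)C)[C@]12S(=O)c1ccc(C)cc1 | intermediate
18 | 3-(benzyloxy)-8-[4-(benzyloxy)benzyl]-2-[4-(benzyloxy)phenyl]-5-methoxy-5,7-bis(trimethylsilyloxy)-5,8-dihydro-4H-chromen-4-one, mixture of diastereomers (not isolated) | O=c1c(OCc2ccccc2)c(-c2ccc(OCc3ccccc3)cc2)oc2c1C(OC)(O[Si](C)(C)C)C=C(O[Si](C)(C)C)C2Cc1ccc(OCc2ccccc2)cc1 | intermediate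
19 | 3-(benzyloxy)-8-[4-(benzyloxy)benzyl]-2-[4-(benzyloxy)phenyl]-5,7-bis(trimethylsilyloxy)-4H-chromen-4-one (not isolated) | O=c1c(OCc2ccccc2)c(-c2ccc(OCc3ccccc3)cc2)oc2c(Cc3ccc(OCc4ccccc4)cc3)c(O[Si](C)(C)C)cc(O[Si](C)(C)C)c12 | intermediate
20 | 3-(benzyloxy)-8-[4-(benzyloxy)benzyl]-2-[4-(benzyloxy)phenyl]-5,7-dihydroxy-4H-chromen-4-one (key-step product) | O=c1c(OCc2ccccc2)c(-c2ccc(OCc3ccccc3)cc2)oc2c(Cc3ccc(OCc4ccccc4)cc3)c(O)cc(O)c12 | intermediate
21 | 8-C-p-hydroxybenzylkaempferol, 3,5,7-trihydroxy-8-(4-hydroxybenzyl)-2-(4-hydroxyphenyl)-4H-chromen-4-one | O=c1c(O)c(-c2ccc(O)cc2)oc2c(Cc3ccc(O)cc3)c(O)cc(O)c12 | target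

Total step count: 11. Longest linear sequence: 8 steps (steps 1 to 6, then 10 and 11); the diene arm (steps 7 to 9) joins at step 10.

Steps most likely to fail

1. Step 10 (proposed new method). The sulfinylpyranone may be too weak a dienophile, so that the diene is lost to protodesilylation by the liberated sulfenic acid before it adds. Addition may also stop after the conjugate-addition stage, with ring C opening by retro-oxa-Michael cleavage instead of ring A closing, or aromatisation may stall. The fallback uses only known reactions and takes ring A from a ready-made flavonol instead of building it; it sets out from chloride 11 and comes back to the route at target 21. Commercial kaempferol would be perbenzylated (BnBr, K2CO3, DMF, 80 °C) to 3,5,7-tris(benzyloxy)-2-[4-(benzyloxy)phenyl]-4H-chromen-4-one F1. Iodination (N-iodosuccinimide, cat. CF3CO2H, CH2Cl2), which 5,7-dialkoxyflavones with an alkylated 5-oxygen take up at C8, should give 3,5,7-tris(benzyloxy)-2-[4-(benzyloxy)phenyl]-8-iodo-4H-chromen-4-one F2. Chloride 11 would be converted with zinc dust and LiCl in THF into [4-(benzyloxy)benzyl]zinc chloride F3. Negishi coupling of F2 with F3 (Pd(OAc)2, SPhos, THF, 50 °C) should give 3,5,7-tris(benzyloxy)-8-[4-(benzyloxy)benzyl]-2-[4-(benzyloxy)phenyl]-4H-chromen-4-one F4, which the conditions of step 11 would debenzylate to 21.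

2. Step 5. Thiolate may add conjugatively at C6 of the bromopyranone, leading to cine substitution or ring opening, or it may deactivate the palladium catalyst so that C–S coupling stalls. The fallback reverses the polarity and uses electrophilic sulfur on the nucleophilic C5; it sets out from pyranone 5 (bypassing bromide 6) and comes back at sulfide 8. Thiol 7 would be converted in the flask with N-chlorosuccinimide (CH2Cl2, 0 °C) into 4-methylbenzenesulfenyl chloride F5, which would be added to 5; Et3N would then take up the hydrogen chloride to leave 8.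

3. Step 4. Site selectivity may be lost, through competing bromination ortho to the benzyloxy group of the 2-aryl ring or through double bromination. The fallback brominates before the aryl ring is present; it sets out from bromide 3 and comes back at bromide 6. NBS in DMF should convert 3 into 3-(benzyloxy)-2,5-dibromo-4H-pyran-4-one F6. A site-selective Suzuki–Miyaura coupling with one equivalent of boronic acid 4 under the conditions of step 3 should then take place at the C2–Br bond, since a β-bromo enone adds to zerovalent palladium faster than an α-bromo enone, to give 6.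

Further compounds

F1 | step 10 | 3,5,7-tris(benzyloxy)-2-[4-(benzyloxy)phenyl]-4H-chromen-4-one | O=c1c(OCc2ccccc2)c(-c2ccc(OCc3ccccc3)cc2)oc2cc(OCc3ccccc3)cc(OCc3ccccc3)c12
F2 | step 10 | 3,5,7-tris(benzyloxy)-2-[4-(benzyloxy)phenyl]-8-iodo-4H-chromen-4-one | O=c1c(OCc2ccccc2)c(-c2ccc(OCc3ccccc3)cc2)oc2c(I)c(OCc3ccccc3)cc(OCc3ccccc3)c12
F3 | step 10 | [4-(benzyloxy)benzyl]zinc chloride | Cl[Zn]Cc1ccc(OCc2ccccc2)cc1
F4 | step 10 | 3,5,7-tris(benzyloxy)-8-[4-(benzyloxy)benzyl]-2-[4-(benzyloxy)phenyl]-4H-chromen-4-one | O=c1c(OCc2ccccc2)c(-c2ccc(OCc3ccccc3)cc2)oc2c(Cc3ccc(OCc4ccccc4)cc3)c(OCc3ccccc3)cc(OCc3ccccc3)c12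
F5 | step 5 | 4-methylbenzenesulfenyl chloride | Cc1ccc(SCl)cc1
F6 | step 4 | 3-(benzyloxy)-2,5-dibromo-4H-pyran-4-one | O=c1c(Br)coc(Br)c1OCc1ccccc1
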